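**Retrosynthetic overview**
- The target is released from the methyl ester / acetate 17 by one global saponification.
- The thiazole ring is the only ring made, last of all, by Hantzsch condensation of bromoketone 15 (fragment B) with thioamide 6 (fragment A). The pyridine ring is bought intact in 7.
- Fragment B comes from 3-hydroxy-4-methoxypicolinic acid 7: C6 bromination para to OH, O-methylation, ester → methyl ketone (Weinreb), C6–Br → CO2Me (Pd carbonylation), then α-bromination.
- Fragment A comes from achiral 7-oxooctanoic acid 1: primary amide, ketoreductase reduction setting the (S)-carbinol, acetate protection, thionation.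

Assumption: 7-oxooctanoic acid and 3-hydroxy-4-methoxypicolinic acid are bought, and a Prelog-selective ketoreductase is picked from a commercial screening panel.

**Route**

Step 1
Reactants: 1 7-oxooctanoic acid
Product: 3 7-oxooctanamide, via acyl imidazolide 2 (not isolated)
Conditions: CDI (1.1 equiv), THF, rt, 1 h; then 28% aq NH3 (5 equiv), 0 °C → rt
Reagents that add atoms: ammonia, SMILES N
Why: CDI activates the acid as its acyl imidazolide, which ammonia opens to the primary amide (nucleophilic acyl substitution), the remote ketone being restored on aqueous work-up.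

Step 2
Reactants: 3 7-oxooctanamide
Product: 4 (7S)-7-hydroxyoctanamide
Conditions: (S)-selective NADPH-dependent ketoreductase (alcohol dehydrogenase class), NADP+ (cat.), iPrOH (10% v/v), KH2PO4/K2HPO4 buffer pH 7.0, MgSO4 (1 mM), 30 °C
Reagents that add atoms: none
Why: Biocatalytic asymmetric ketone reduction: the Prelog-selective ketoreductase delivers hydride from NADPH to the Re face of the methyl ketone, giving the (S)-carbinol in >99% ee, with isopropanol recycling the cofactor.

Step 3
Reactants: 4 (7S)-7-hydroxyoctanamide
Product: 5 (2S)-8-amino-8-oxooctan-2-yl acetate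
Conditions: Ac2O (1.2 equiv), pyridine (2 equiv), DMAP (5 mol%), CH2Cl2, 0 °C → rt
Reagents that add atoms: acetic anhydride, SMILES CC(=O)OC(C)=O
Why: DMAP-catalysed O-acylation of the secondary alcohol is far faster than N-acylation of the primary amide and leaves the C–O bond, and so the (S) centre, untouched.

Step 4
Reactants: 5 (2S)-8-amino-8-oxooctan-2-yl acetate
Product: 6 (2S)-8-amino-8-sulfanylideneoctan-2-yl acetate
Conditions: Lawesson's reagent (0.55 equiv), THF, rt, 3 h
Reagents that add atoms: Lawesson's reagent, SMILES COc1ccc(cc1)P1(=S)SP(=S)(S1)c1ccc(OC)cc1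
Why: Lawesson thionation exchanges the amide oxygen for sulfur through a Wittig-like four-membered P–S–C–O intermediate at room temperature, where the acetate ester is inert.

Step 5
Reactants: 7 3-hydroxy-4-methoxypyridine-2-carboxylic acid
Product: 8 methyl 3-hydroxy-4-methoxypyridine-2-carboxylate
Conditions: conc. H2SO4 (2 equiv), MeOH, reflux, 16 h; NaHCO3 work-up
Reagents that add atoms: methanol, SMILES CO
Why: Fischer esterification masks the acid so the following bromination cannot end in ipso bromodecarboxylation ortho to the hydroxyl.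

Step 6
Reactants: 8 methyl 3-hydroxy-4-methoxypyridine-2-carboxylate
Product: 9 methyl 6-bromo-3-hydroxy-4-methoxypyridine-2-carboxylate
Conditions: NBS (1.05 equiv), MeCN, 0 °C → rt
Reagents that add atoms: N-bromosuccinimide, SMILES O=C1CCC(=O)N1Br
Why: Electrophilic aromatic bromination goes to C6, the only open position para to the hydroxyl and alpha to nitrogen, since C2 and C4 are blocked and C5 is only meta to the hydroxyl.

Step 7
Reactants: 9 methyl 6-bromo-3-hydroxy-4-methoxypyridine-2-carboxylate
Product: 10 methyl 6-bromo-3,4-dimethoxypyridine-2-carboxylate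
Conditions: MeI (1.5 equiv), K2CO3 (2 equiv), DMF, rt
Reagents that add atoms: iodomethane, SMILES CI
Why: Williamson O-methylation of the pyridinol; the ring nitrogen, flanked by Br and CO2Me, is too hindered and electron-poor to be alkylated.

Step 8
Reactants: 10 methyl 6-bromo-3,4-dimethoxypyridine-2-carboxylate
Product: 11 6-bromo-N,3,4-trimethoxy-N-methylpyridine-2-carboxamide
Conditions: MeNH(OMe)·HCl (3 equiv), AlMe3 (3 equiv), CH2Cl2, 0 °C → rt; 1 M HCl quench
Reagents that add atoms: N,O-dimethylhydroxylamine hydrochloride, SMILES CNOC.Cl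
Why: Weinreb aminolysis: the aluminium amide formed from AlMe3 and the amine salt converts the activated picolinate ester directly into the N-methoxy-N-methylamide without touching the C–Br bond.

Step 9
Reactants: 11 6-bromo-N,3,4-trimethoxy-N-methylpyridine-2-carboxamide
Product: 12 1-(6-bromo-3,4-dimethoxypyridin-2-yl)ethan-1-one
Conditions: MeMgBr (1.3 equiv), THF, −10 → 0 °C; 1 M HCl quench
Reagents that add atoms: methylmagnesium bromide, SMILES C[Mg]Br
Why: Weinreb ketone synthesis: Grignard addition stops at the stable magnesium chelate, which gives the methyl ketone only on quench, and MeMgBr does not exchange with the bromopyridine at this temperature.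

Step 10
Reactants: 12 1-(6-bromo-3,4-dimethoxypyridin-2-yl)ethan-1-one
Product: 13 methyl 6-acetyl-4,5-dimethoxypyridine-2-carboxylate
Conditions: Pd(OAc)2 (5 mol%), 1,1'-bis(diphenylphosphino)ferrocene (6 mol%), CO (3 bar), Et3N (2 equiv), MeOH/DMF 1:1, 70 °C
Reagents that add atoms: carbon monoxide, SMILES [C-]#[O+]; methanol, SMILES CO
Why: Palladium-catalysed methoxycarbonylation: zerovalent palladium formed in situ inserts into the activated 2-pyridyl C–Br bond, and CO insertion followed by methanolysis gives the ester while the ketone is inert to Et3N.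

Step 11
Reactants: 13 methyl 6-acetyl-4,5-dimethoxypyridine-2-carboxylate
Product: 15 methyl 6-(2-bromoacetyl)-4,5-dimethoxypyridine-2-carboxylate, via silyl enol ether 14 (not isolated)
Conditions: TMSOTf (1.2 equiv), Et3N (1.5 equiv), CH2Cl2, 0 °C; then NBS (1.05 equiv), THF, 0 °C; aq NaHCO3 work-up
Reagents that add atoms: N-bromosuccinimide, SMILES O=C1CCC(=O)N1Br
Why: Soft enolisation to the trimethylsilyl enol ether followed by electrophilic bromination with NBS gives clean mono-α-bromination at the only enolisable carbon, without acid or free bromine.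

Step 12
Reactants: 15 methyl 6-(2-bromoacetyl)-4,5-dimethoxypyridine-2-carboxylate; 6 (2S)-8-amino-8-sulfanylideneoctan-2-yl acetate (1.1 equiv)
Product: 17 methyl 6-{2-[(6S)-6-(acetyloxy)heptyl]-1,3-thiazol-4-yl}-4,5-dimethoxypyridine-2-carboxylate, via hydroxythiazoline 16 (not isolated)
Conditions: KHCO3 (4 equiv), DME, −15 °C → rt; then TFAA (3 equiv), 2,6-lutidine (6 equiv), −15 → 0 °C
Reagents that add atoms: none
Why: Hantzsch thiazole synthesis in its buffered two-stage form: S-alkylation and ring closure onto the ketone give the hydroxythiazoline, which TFAA/2,6-lutidine dehydrates to the thiazole without acid that could cleave the acetate, the remote (S) centre not being involved.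

Step 13
Reactants: 17 methyl 6-{2-[(6S)-6-(acetyloxy)heptyl]-1,3-thiazol-4-yl}-4,5-dimethoxypyridine-2-carboxylate
Product: 18 6-{2-[(6S)-6-hydroxyheptyl]-1,3-thiazol-4-yl}-4,5-dimethoxypyridine-2-carboxylic acid
Conditions: LiOH·H2O (4 equiv), THF/MeOH/H2O 3:1:1, rt; then 1 M HCl to pH 3–4
Reagents that add atoms: lithium hydroxide, SMILES [Li+].[OH-]
Why: Saponification by acyl–oxygen cleavage removes the methyl ester and the acetate in one operation and leaves the carbinol configuration untouched.

**Compound list**
1 | 7-oxooctanoic acid | CC(=O)CCCCCC(O)=O | starting material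
2 | 1-(1H-imidazol-1-yl)octane-1,7-dione (acyl imidazolide) | CC(=O)CCCCCC(=O)n1ccnc1 | intermediate
3 | 7-oxooctanamide | CC(=O)CCCCCC(N)=O | intermediate
4 | (7S)-7-hydroxyoctanamide | C[C@H](O)CCCCCC(N)=O | intermediate
5 | (2S)-8-amino-8-oxooctan-2-yl acetate | C[C@H](OC(C)=O)CCCCCC(N)=O | intermediate
6 | (2S)-8-amino-8-sulfanylideneoctan-2-yl acetate (primary thioamide) | C[C@H](OC(C)=O)CCCCCC(N)=S | intermediate
7 | 3-hydroxy-4-methoxypyridine-2-carboxylic acid | COc1ccnc(C(O)=O)c1O | starting material
8 | methyl 3-hydroxy-4-methoxypyridine-2-carboxylate | COC(=O)c1nccc(OC)c1O | intermediate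
9 | methyl 6-bromo-3-hydroxy-4-methoxypyridine-2-carboxylate | COC(=O)c1nc(Br)cc(OC)c1O | intermediate
10 | methyl 6-bromo-3,4-dimethoxypyridine-2-carboxylate | COC(=O)c1nc(Br)cc(OC)c1OC | intermediate
11 | 6-bromo-N,3,4-trimethoxy-N-methylpyridine-2-carboxamide | CON(C)C(=O)c1nc(Br)cc(OC)c1OC | intermediate
12 | 1-(6-bromo-3,4-dimethoxypyridin-2-yl)ethan-1-one | CC(=O)c1nc(Br)cc(OC)c1OC | intermediate
13 | methyl 6-acetyl-4,5-dimethoxypyridine-2-carboxylate | CC(=O)c1nc(C(=O)OC)cc(OC)c1OC | intermediate
14 | methyl 4,5-dimethoxy-6-{1-[(trimethylsilyl)oxy]ethenyl}pyridine-2-carboxylate (silyl enol ether) | C=C(O[Si](C)(C)C)c1nc(C(=O)OC)cc(OC)c1OC | intermediate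
15 | methyl 6-(2-bromoacetyl)-4,5-dimethoxypyridine-2-carboxylate | BrCC(=O)c1nc(C(=O)OC)cc(OC)c1OC | intermediate
16 | methyl 6-{(4RS)-2-[(6S)-6-(acetyloxy)heptyl]-4-hydroxy-4,5-dihydro-1,3-thiazol-4-yl}-4,5-dimethoxypyridine-2-carboxylate (hydroxythiazoline, both C4 epimers) | C[C@H](OC(C)=O)CCCCCC1=NC(O)(CS1)c1nc(C(=O)OC)cc(OC)c1OC | intermediate
17 | methyl 6-{2-[(6S)-6-(acetyloxy)heptyl]-1,3-thiazol-4-yl}-4,5-dimethoxypyridine-2-carboxylate | C[C@H](OC(C)=O)CCCCCc1nc(cs1)-c1nc(C(=O)OC)cc(OC)c1OC | intermediate
18 | 6-{2-[(6S)-6-hydroxyheptyl]-1,3-thiazol-4-yl}-4,5-dimethoxypyridine-2-carboxylic acid | C[C@H](O)CCCCCc1nc(cs1)-c1nc(C(O)=O)cc(OC)c1OC | target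

**Totals**
Total step count: 13. Longest linear sequence: 9 steps (steps 5–13, from 7); the side-chain branch is steps 1–4.

**Three steps most likely to fail**

Step 2 (ketoreductase reduction; risk: no panel enzyme gives both high conversion and high ee on this amide). The fallback sets out from 3 and comes back at 4. Ketone 3 is reduced with NaBH4 in MeOH at 0 °C to racemic 7-hydroxyoctanamide F1. F1 is then resolved with immobilised Candida antarctica lipase B and vinyl acetate in 2-MeTHF at 30 °C. Following the Kazlauskas rule the lipase acetylates the (R)-alcohol to (2R)-8-amino-8-oxooctan-2-yl acetate F2 and leaves the (S)-alcohol. Stopping at about 55% conversion and separating by chromatography gives 4 in high ee, at the cost of at most half the material.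

Step 4 (Lawesson thionation of a primary amide; risk: partial dehydration to the nitrile and phosphorus by-products that are hard to remove). The fallback sets out from 5 and comes back at 6. Amide 5 is deliberately dehydrated with TFAA/pyridine in CH2Cl2 at 0 °C to (2S)-7-cyanoheptan-2-yl acetate F3. Hydrogen sulfide is then added across the nitrile with NaSH·xH2O and MgCl2·6H2O in DMF at rt, giving thioamide 6 with no phosphorus reagent involved.

Step 11 (α-bromination; risk: hydrolysis of the enol silane back to 13, or dibromination). The fallback sets out from 13 and comes back at 17. Ketone 13 is oxidised at the α-carbon with the hypervalent iodine reagent PhI(OH)OTs in MeCN at 80 °C to methyl 4,5-dimethoxy-6-{2-[(4-methylbenzenesulfonyl)oxy]acetyl}pyridine-2-carboxylate F4. This α-sulfonyloxy ketone takes the place of 15 in the step 12 protocol with thioamide 6, passing through hydroxythiazoline 16 to thiazole 17.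

**Further compounds**
F1 | step 2 | racemic 7-hydroxyoctanamide | CC(O)CCCCCC(N)=O
F2 | step 2 | (2R)-8-amino-8-oxooctan-2-yl acetate | C[C@@H](OC(C)=O)CCCCCC(N)=O
F3 | step 4 | (2S)-7-cyanoheptan-2-yl acetate | C[C@H](OC(C)=O)CCCCCC#N
F4 | step 11 | methyl 4,5-dimethoxy-6-{2-[(4-methylbenzenesulfonyl)oxy]acetyl}pyridine-2-carboxylate | COC(=O)c1cc(OC)c(OC)c(n1)C(=O)COS(=O)(=O)c1ccc(C)cc1
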